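In 2.5 h the substrate divides between two paths, one that needs dissolved gas and one that does not.

substrate 0.10 M; gas phase 6.2 mM (held); time 2.5 h

    dissolved gas → decomposition product (k1 = 2.8 × 10⁻⁵ /min)
    crystals ⇌ target, rate k2*(cs2 - [target]) while solid is left; crystals form when [target] > cs2 (cs2 = 40 mM, k2 = 3.6 /min)
    substrate → side product (k3 = 0.0038 /min)
    gas phase ⇌ dissolved gas, rate k4*(csat - [dissolved gas]) (k4 = 0.86 /min, csat = 6.2 mM)
    2 dissolved gas → self-condensation product (k5 = 1.7 /M/min)
    substrate + dissolved gas → target (k6 = 1.5 /M/min)

- amounts and yields of target count crystals too
- where a step has two of a species, its rate is k times that concentration squared, and two are used at each turn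
- given per volume of solution although it is solid: crystals
- at the start none of the gas is dissolved
- run time (flask): 2.5 h

- target and crystals together at 2.5 h, in percent of the substrate charged
- the change that raises the amount of target and crystals together at 2.5 h, in percent of the substrate charged most ("none" if none brings more than 2 percentage points) (eta / epsilon / beta / delta / none)
- amount of target and crystals together at 2.5 h, in percent of the substrate charged, after epsilon

- eta: doubling the solubility in step 2, all else as stated
- epsilon: doubling the saturation concentration of gas phase, all else as stated
- beta: doubling the transfer coefficient of step 4, all else as stated
- delta: doubling the dissolution coefficient of step 2, all else as stated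

**The yield rule.** Let b be the dissolved gas. At steady b the substrate decays pseudo-first-order with K = 0.0038 /min + 1.5 /M/min·b, and the share 1.5 /M/min·b/K of what reacts becomes target. Crystals count as target, so the crystal step drops out of the sum. The yield Y is that share times the part of the substrate gone by time t, where exp(−Kt) is the part left. Y rises with b, so bounds on b bound Y.

**Upper bound.** The gas starts at zero and is fed towards 6.2 mM. Setting b there gives Y = 61.0%.

**Lower bound.** Transfer must balance consumption. Consumption per unit of b is greatest with the full charge of substrate and b at saturation, so the balance level stands near or above 5.17 mM. Starting from zero, b approaches that level with a time constant of about 0.970 min, so it needs about 2.91 min to come close. Passing over those minutes and taking that level from the start gives Y = 55.3%, less than the upper bound.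

**Tightening.** I replace the curve by the mean gas level, the balance level at the mean substrate. The lower-bound decay puts that mean at 47.5 mM, so the level is 5.60 mM. Then K = 0.0122 /min, the share is 68.8%, and Y = 57.8%. Substrate turns over fastest at the start, where the level is nearer 5.17 mM, lower than the mean, so I expect this to lean high.

**The forecast.** It gives 57%, from 54% to 60%, a value inside my bracket. It picks epsilon, with 77% after it, saying: “doubling the saturation concentration roughly doubles the dissolved gas and so beats the side reaction far better than any other change”.

**The result.** The flask gives 57.3%, which is 0.50 percentage points below my figure. The best change is epsilon, worth 20 points, and it reaches 77.2%.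

**Read later.** I keep K and the share and read the same flask at 6.0 h. The rule leaves 1.24% of the substrate and gives Y = 67.9%. That flask holds 1.10% of its substrate, with target and crystals together at 67.8%.

The constants are made up; no experiment stands behind them.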